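Everything depends on reading the 2,5-dihydrofuran (carotenoid numbering) as an oxygen-expanded cyclobutene: without its oxygen, C5, C6, C7 and C8 form a four-membered ring that shares the C5–C6 bond with ring A and can come from a ketene-type C5=C8 unit and a C6≡C7 triple bond. The key step lets a chiral keteniminium ion add to a tethered terminal alkyne, which makes C5–C6 and C7–C8, closes ring A and the cyclobutene and sets quaternary C5 in one operation; Baeyer–Villiger oxidation then inserts the oxygen between C5 and C8. Its precursor is an open-chain (2R,5R)-2,5-dimethylpyrrolidine amide of 2,6,6-trimethyloct-7-ynoic acid bearing a non-participating acetoxy group at carotenoid C3.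

Key step: step 9

Remarks

- Numbering: atoms carry carotenoid numbers. Ring A is C1–C6 (C1 gem-dimethyl carbon, C3 carbinol carbon, C5 methyl-bearing quaternary carbon), the dihydrofuran is O–C5–C6=C7–C8, and the chain runs C9–C15 and then C15'–C10'.
- Reading of the target: (3S,5R,8R). The SMILES places C8 and C11 cis across C9=C10 (9Z) and makes the other five chain double bonds E, so the C9–C11 unit is built as the Z-alkenyl isomer (steps 16–18).
- Design of the precursor: C3 passes through step 9 as an acetate and not as a ketal. An ether-type oxygen γ to the amide carbon adds to C8 of a keteniminium ion through a five-membered ring, and a ketal would then fragment. Both C3 epimers are carried and merged by oxidation in step 12.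
- Assumption: the facial sense of the (2R,5R)-amine in step 9 is taken from a steric model and is to be confirmed at compound 24. If it proves opposite, the (2S,5S)-amine is used in step 4 and nothing else changes.

Step 1
Reactants: 1 methyl 3,3-dimethylpent-4-enoate
Product: 3 methyl 3,3-dimethyl-4-oxobutanoate, via ozonide 2 (not isolated)
Conditions: O3, CH2Cl2, −78 °C; then Me2S, −78 → 20 °C
Reagents that add atoms: ozone, [O-][O+]=O
Why: Ozonolysis with reductive work-up cleaves the only C=C bond and leaves a non-enolisable aldehyde next to the quaternary carbon.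

Step 2
Reactants: 3 methyl 3,3-dimethyl-4-oxobutanoate; 4 dimethyl (1-diazo-2-oxopropyl)phosphonate
Product: 5 methyl 3,3-dimethylpent-4-ynoate
Conditions: K2CO3, MeOH, 0 → 20 °C
Reagents that add atoms: none
Why: Seyferth–Gilbert homologation in its Ohira–Bestmann form turns the hindered aldehyde into the terminal alkyne under carbonate conditions that spare the ester and avoid the cyclopropane or bromolactone formation that a dibromination–elimination sequence on this skeleton would risk.

Step 3
Reactants: 5 methyl 3,3-dimethylpent-4-ynoate; 6 tert-butyl acetate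
Product: 8 tert-butyl 5,5-dimethyl-3-oxohept-6-ynoate, via lithium enolate 7 (not isolated)
Conditions: LiN(i-Pr)2 (3.2 equiv), 6 (3 equiv), THF, −78 °C; then 5, −78 → −30 °C; cold 1 M HCl
Reagents that add atoms: none
Why: Crossed Claisen condensation, in which the excess ester enolate adds to the methyl ester and the β-keto ester is stored as its enolate, so that no second addition occurs.

Step 4
Reactants: 9 (2R,5R)-2,5-dimethylpyrrolidine; 10 2-bromopropanoyl bromide
Product: 11 2-bromo-1-[(2R,5R)-2,5-dimethylpyrrolidin-1-yl]propan-1-one (both epimers at the C–Br carbon)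
Conditions: K2CO3, CH2Cl2/H2O, 0 °C
Reagents that add atoms: none
Why: Schotten–Baumann N-acylation of the hindered secondary amine by the acid bromide; the bromine-bearing centre is left unresolved because it becomes C5, which is planarised in step 9.

Step 5
Reactants: 8 tert-butyl 5,5-dimethyl-3-oxohept-6-ynoate; 11 the bromoamide
Product: 13 tert-butyl 2-{1-[(2R,5R)-2,5-dimethylpyrrolidin-1-yl]-1-oxopropan-2-yl}-5,5-dimethyl-3-oxohept-6-ynoate (diastereomer mixture), via sodium enolate 12 (not isolated)
Conditions: NaH (1.05 equiv), THF, 0 °C; then 11, NaI (0.2 equiv), DMF, 50 °C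
Reagents that add atoms: none
Why: SN2 C-alkylation of the soft β-keto ester enolate by the α-halo amide forms the C4–C5 bond and the 1,4-dicarbonyl array more reliably than alkylation of a simple ketone enolate with a secondary halide.

Step 6
Reactants: 13 the alkylated β-keto ester
Product: 15 1-[(2R,5R)-2,5-dimethylpyrrolidin-1-yl]-2,6,6-trimethyloct-7-yne-1,4-dione (both C2 epimers), via β-keto acid 14 (not isolated)
Conditions: CF3CO2H, CH2Cl2, 20 °C; then toluene, 80 °C
Reagents that add atoms: none
Why: Acidolysis of the tert-butyl ester followed by thermal decarboxylation of the β-keto acid (acetoacetic ester ketone synthesis) leaves the γ-keto amide.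

Step 7
Reactants: 15 the γ-keto amide
Product: 16 1-[(2R,5R)-2,5-dimethylpyrrolidin-1-yl]-4-hydroxy-2,6,6-trimethyloct-7-yn-1-one (C2 and C4 epimers)
Conditions: NaBH4, MeOH, 0 °C
Reagents that add atoms: none
Why: Chemoselective borohydride reduction of the ketone beside the tertiary amide and the alkyne; the new carbinol centre (carotenoid C3) need not be controlled because it is reoxidised in step 12.

Step 8
Reactants: 16 the γ-hydroxy amide
Product: 17 1-[(2R,5R)-2,5-dimethylpyrrolidin-1-yl]-2,6,6-trimethyl-1-oxooct-7-yn-4-yl acetate (C2 and C4 epimers)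
Conditions: Ac2O, pyridine, 4-(dimethylamino)pyridine (cat.), CH2Cl2, 20 °C
Reagents that add atoms: acetic anhydride, CC(=O)OC(C)=O
Why: O-Acylation gives C3 an ester oxygen that is too weakly nucleophilic to add to the keteniminium carbon in step 9.

Step 9
Reactants: 17 the acetoxy alkynyl amide
Product: 20 (6R)-2,2,6-trimethyl-7-oxobicyclo[4.2.0]oct-1(8)-en-4-yl acetate (ring A-fused cyclobutenone; 5R in carotenoid numbering; both C3 epimers), via keteniminium triflate 18 (not isolated), via cyclobuteniminium triflate 19 (not isolated)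
Conditions: Tf2O (1.2 equiv), 2,6-di-tert-butyl-4-methylpyridine (1.5 equiv), ClCH2CH2Cl (0.02 M), −20 → 70 °C; then H2O, NaHCO3, THF, 40 °C
Reagents that add atoms: water, O
Why: O-Triflation of the amide and removal of the C5 proton by the hindered pyridine give a keteniminium ion in which C5 is planar (so the C5 epimers of 17 converge), its central carbon C8 is attacked by the terminal alkyne carbon C7, and the vinyl cation developing at C6 is captured by C5 in a stepwise polar [2+2] cycloaddition whose cyclobuteniminium salt is hydrolysed to the enone. The closest known reactions are the intermolecular keteniminium–alkyne cycloadditions that give cyclobutenones and the intramolecular keteniminium–alkene cycloadditions steered by the same C2-symmetric pyrrolidine, so the present case joins two established variants and is not itself demonstrated. Ring A (six-membered) closes through the C5–C6 bond with the triple bond exocyclic to it (6-exo-dig sense, helped by the gem-dialkyl effect of C1), and the cyclobutene closes as the C7–C8 and C5–C6 bonds tie the two alkyne carbons to the C5=C8 unit. The only new stereocentre, quaternary C5, is controlled by the (2R,5R)-pyrrolidine on nitrogen, whose methyl group on the tether side of the cumulene is expected to keep the C7–H end of the alkyne away, so that C6 bonds to the Si face of C5 (5R). The step needs regioselectivity, secured by the polarisation of the terminal alkyne (cation at the internal carbon) and by the four-atom tether, and it needs the absence of internal nucleophiles, secured by the acetate at C3.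

Step 10
Reactants: 20 the cyclobutenone
Product: 21 (7aR)-4,4,7a-trimethyl-2-oxo-2,4,5,6,7,7a-hexahydro-1-benzofuran-6-yl acetate (butenolide; both C6 epimers)
Conditions: mCPBA, NaHCO3, CH2Cl2, 0 → 20 °C
Reagents that add atoms: 3-chloroperoxybenzoic acid, OOC(=O)c1cccc(Cl)c1
Why: Baeyer–Villiger oxidation of the strained enone, in which the quaternary C5 migrates with retention in preference to the vinylic C7, places the ring oxygen on C5, and the electron-poor double bond is not epoxidised.

Step 11
Reactants: 21 the butenolide acetate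
Product: 22 (7aR)-6-hydroxy-4,4,7a-trimethyl-5,6,7,7a-tetrahydro-1-benzofuran-2(4H)-one (loliolide together with its C6 epimer)
Conditions: K2CO3 (0.2 equiv), MeOH, 0 → 20 °C
Reagents that add atoms: none
Why: Base-catalysed transesterification removes the acetate while the butenolide of a tertiary alcohol stays closed.

Step 12
Reactants: 22 the hydroxy butenolides
Product: 23 (7aR)-4,4,7a-trimethyl-7,7a-dihydro-1-benzofuran-2,6(4H,5H)-dione (dehydrololiolide)
Conditions: Dess–Martin periodinane, NaHCO3, CH2Cl2, 20 °C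
Reagents that add atoms: none
Why: Periodinane oxidation under neutral conditions converts both C3 epimers into one ketone without triggering β-elimination of the lactone oxygen.

Step 13
Reactants: 23 dehydrololiolide
Product: 24 (6S,7aR)-6-hydroxy-4,4,7a-trimethyl-5,6,7,7a-tetrahydro-1-benzofuran-2(4H)-one (loliolide; 3S,5R in carotenoid numbering)
Conditions: LiBH(s-Bu)3 (1.1 equiv), THF, −78 °C; then H2O
Reagents that add atoms: none
Why: Ketone reduction by a bulky hydride: the axial methyl groups on C1 and C5 close the axial trajectory, so hydride enters equatorially and gives the axial (3S)-alcohol cis to the C5 methyl, while the β,β-disubstituted butenolide is not reduced at this temperature.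

Step 14
Reactants: 24 loliolide
Product: 25 (6S,7aR)-4,4,7a-trimethyl-2,4,5,6,7,7a-hexahydro-1-benzofuran-2,6-diol (lactol; both C2 epimers)
Conditions: i-Bu2AlH (3 equiv), CH2Cl2, −78 °C; aq. potassium sodium tartrate
Reagents that add atoms: none
Why: Partial reduction of the lactone stops at the tetrahedral aluminate, which gives the lactol on work-up; one hydride equivalent is consumed by the free hydroxyl.

Step 15
Reactants: 25 the lactol
Product: 26 (6S,7aR)-2-methoxy-4,4,7a-trimethyl-2,4,5,6,7,7a-hexahydro-1-benzofuran-6-ol (methyl acetal; both C2 epimers)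
Conditions: MeOH, pyridinium p-toluenesulfonate (cat.), 20 °C
Reagents that add atoms: methanol, CO
Why: Acid-catalysed acetal exchange through the allyl-stabilised oxocarbenium ion gives the mixed acetal at C8, and both anomers converge in step 19.

Step 16
Reactants: 27 but-2-yn-1-ol
Product: 29 (Z)-3-iodobut-2-en-1-ol, via alkenylaluminate 28 (not isolated)
Conditions: NaAlH2(OCH2CH2OMe)2, THF, 0 → 20 °C; then I2, −78 °C
Reagents that add atoms: iodine, II
Why: Alkoxide-directed trans-hydroalumination of the propargylic alcohol places aluminium on C3 cis to the CH2O group, and iodinolysis with retention gives the Z-iodoalkene that carries the 9Z geometry of the target.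

Step 17
Reactants: 29 (Z)-3-iodobut-2-en-1-ol
Product: 30 (Z)-tert-butyl[(3-iodobut-2-en-1-yl)oxy]dimethylsilane
Conditions: t-BuMe2SiCl, imidazole, CH2Cl2, 20 °C
Reagents that add atoms: tert-butyl(chloro)dimethylsilane, CC(C)(C)[Si](C)(C)Cl
Why: Silyl ether formation masks the primary alcohol for the lithiation.

Step 18
Reactants: 30 the silyl ether
Product: 33 [4-{[tert-butyl(dimethyl)silyl]oxy}but-2-en-2-yl]boronic acid with boron cis to the CH2O group (E by the sequence rule only because CH3 outranks B), via alkenyllithium 31 (not isolated), via lithium triisopropoxyborate 32 (not isolated)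
Conditions: t-BuLi (2.1 equiv), Et2O, −78 °C; B(Oi-Pr)3, −78 → 0 °C; cold 1 M HCl (brief)
Reagents that add atoms: triisopropyl borate, CC(C)OB(OC(C)C)OC(C)C; water, O
Why: Iodine–lithium exchange with retention of alkene geometry and immediate trapping by the borate at −78 °C, before 1,4-migration of silicon from oxygen to carbon can set in, give the alkenylboronic acid after hydrolysis.

Step 19
Reactants: 26 the methyl acetal; 33 the alkenylboronic acid
Product: 34 (2R,6S,7aR)-2-[(2Z)-4-{[tert-butyl(dimethyl)silyl]oxy}but-2-en-2-yl]-4,4,7a-trimethyl-2,4,5,6,7,7a-hexahydro-1-benzofuran-6-ol (8R,9Z in carotenoid numbering)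
Conditions: Ni(cod)2 (10 mol%), (R,R)-TADDOL-derived P-phenyl phosphonite (20 mol%; the (S,S) ligand if that proves the matched one), 33 (2 equiv), 1,4-dioxane/t-AmOH, 40 °C
Reagents that add atoms: none
Why: Nickel-catalysed Suzuki–Miyaura-type coupling of a cyclic allylic acetal (known for 2-alkoxy-2H-chromenes): the boronic acid ionises the acetal, zerovalent nickel adds to the C6–C7–C8 oxa-allyl cation, and transmetalation with reductive elimination at the less substituted terminus C8 transfers the alkenyl group with retention of its geometry; because the C5 methyl and the C4 methylene flank the ring plane almost symmetrically, the 8R configuration is assigned to the chiral ligand on nickel, and any 8S epimer is removed by chromatography.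

Step 20
Reactants: 34 the coupled silyl ether
Product: 35 (2Z)-3-[(2R,6S,7aR)-6-hydroxy-4,4,7a-trimethyl-2,4,5,6,7,7a-hexahydro-1-benzofuran-2-yl]but-2-en-1-ol
Conditions: Bu4NF, THF, 0 °C
Reagents that add atoms: none
Why: Fluoride-mediated desilylation frees the allylic alcohol under non-acidic conditions that cannot ionise the C8–O bond.

Step 21
Reactants: 35 the allylic alcohol
Product: 37 [(2Z)-3-[(2R,6S,7aR)-6-hydroxy-4,4,7a-trimethyl-2,4,5,6,7,7a-hexahydro-1-benzofuran-2-yl]but-2-en-1-yl]triphenylphosphonium bromide, via allylic bromide 36 (not isolated)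
Conditions: CBr4 (1.1 equiv), PPh3 (1.15 equiv), CH2Cl2, −20 °C; then PPh3 (1.5 equiv), MeCN, 20 °C
Reagents that add atoms: tetrabromomethane, BrC(Br)(Br)Br; triphenylphosphine, c1ccc(cc1)P(c1ccccc1)c1ccccc1
Why: Appel bromination is neutral and selective for the primary allylic alcohol over the hindered axial secondary one, and SN2 displacement by triphenylphosphine gives the phosphonium salt with the Z double bond intact.

Step 22
Reactants: 38 (2E,4E,6E)-2,7-dimethylocta-2,4,6-trienedial; 39 methyl (triphenylphosphoranylidene)acetate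
Product: 40 methyl (2E,4E,6E,8E)-4,9-dimethyl-10-oxodeca-2,4,6,8-tetraenoate
Conditions: 38 (1.5 equiv), CH2Cl2, 0 → 20 °C, slow addition of 39
Reagents that add atoms: none
Why: Wittig reaction of a stabilised ylide with one formyl group of the symmetrical dialdehyde in excess gives the E-enoate, and the remaining aldehyde is deactivated by the longer conjugation.

Step 23
Reactants: 37 the phosphonium bromide; 40 the aldehyde ester
Product: 42 methyl (2E,4E,6E,8E,10E,12Z)-13-[(2R,6S,7aR)-6-hydroxy-4,4,7a-trimethyl-2,4,5,6,7,7a-hexahydro-1-benzofuran-2-yl]-4,9-dimethyltetradeca-2,4,6,8,10,12-hexaenoate, via phosphorus ylide 41 (not isolated)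
Conditions: NaOMe (1.05 equiv), MeOH/CH2Cl2, 0 → 20 °C, dark; then EtOAc/heptane, 70 °C, N2, dark
Reagents that add atoms: none
Why: Wittig olefination of the kind used for C15 plus polyenal couplings in carotenoid chemistry joins C11 to C12; the trisubstituted 9Z bond of the ylide should keep its configuration, and the sterically hindered 11Z portion should isomerise on gentle heating to 11E under conditions that leave the unhindered 9Z bond alone.

Step 24
Reactants: 42 the polyene ester
Product: 43 (2E,4E,6E,8E,10E,12Z)-13-[(2R,6S,7aR)-6-hydroxy-4,4,7a-trimethyl-2,4,5,6,7,7a-hexahydro-1-benzofuran-2-yl]-4,9-dimethyltetradeca-2,4,6,8,10,12-hexaen-1-ol (the target)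
Conditions: i-Bu2AlH (4 equiv), THF, −78 °C; aq. potassium sodium tartrate
Reagents that add atoms: none
Why: 1,2-Reduction of the conjugated ester by the aluminium hydride gives the allylic alcohol without touching the polyene or the dihydrofuran, and the neutral work-up avoids acid-induced epimerisation at C8.

Compound list

1 | methyl 3,3-dimethylpent-4-enoate | COC(=O)CC(C)(C)C=C | starting material
2 | methyl 3-methyl-3-(1,2,4-trioxolan-3-yl)butanoate (ozonide) | COC(=O)CC(C)(C)C1OCOO1 | intermediate
3 | methyl 3,3-dimethyl-4-oxobutanoate | COC(=O)CC(C)(C)C=O | intermediate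
4 | dimethyl (1-diazo-2-oxopropyl)phosphonate | CC(=O)C(=[N+]=[N-])P(=O)(OC)OC | starting material
5 | methyl 3,3-dimethylpent-4-ynoate | COC(=O)CC(C)(C)C#C | intermediate
6 | tert-butyl acetate | CC(=O)OC(C)(C)C | starting material
7 | lithium enolate of tert-butyl acetate | [Li+].[O-]C(=C)OC(C)(C)C | intermediate
8 | tert-butyl 5,5-dimethyl-3-oxohept-6-ynoate | C#CC(C)(C)CC(=O)CC(=O)OC(C)(C)C | intermediate
9 | (2R,5R)-2,5-dimethylpyrrolidine | N1[C@H](C)CC[C@H]1C | starting material
10 | 2-bromopropanoyl bromide | CC(Br)C(=O)Br | starting material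
11 | 2-bromo-1-[(2R,5R)-2,5-dimethylpyrrolidin-1-yl]propan-1-one (both epimers at C2) | CC(Br)C(=O)N1[C@H](C)CC[C@H]1C | intermediate
12 | sodium enolate of 8 | [Na+].C#CC(C)(C)CC(=O)C=C([O-])OC(C)(C)C | intermediate
13 | tert-butyl 2-{1-[(2R,5R)-2,5-dimethylpyrrolidin-1-yl]-1-oxopropan-2-yl}-5,5-dimethyl-3-oxohept-6-ynoate (diastereomer mixture) | C#CC(C)(C)CC(=O)C(C(C)C(=O)N1[C@H](C)CC[C@H]1C)C(=O)OC(C)(C)C | intermediate
14 | 2-{1-[(2R,5R)-2,5-dimethylpyrrolidin-1-yl]-1-oxopropan-2-yl}-5,5-dimethyl-3-oxohept-6-ynoic acid | C#CC(C)(C)CC(=O)C(C(C)C(=O)N1[C@H](C)CC[C@H]1C)C(=O)O | intermediate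
15 | 1-[(2R,5R)-2,5-dimethylpyrrolidin-1-yl]-2,6,6-trimethyloct-7-yne-1,4-dione (both C2 epimers) | C#CC(C)(C)CC(=O)CC(C)C(=O)N1[C@H](C)CC[C@H]1C | intermediate
16 | 1-[(2R,5R)-2,5-dimethylpyrrolidin-1-yl]-4-hydroxy-2,6,6-trimethyloct-7-yn-1-one (C2 and C4 epimers) | C#CC(C)(C)CC(O)CC(C)C(=O)N1[C@H](C)CC[C@H]1C | intermediate
17 | 1-[(2R,5R)-2,5-dimethylpyrrolidin-1-yl]-2,6,6-trimethyl-1-oxooct-7-yn-4-yl acetate (C2 and C4 epimers; key-step precursor) | C#CC(C)(C)CC(OC(C)=O)CC(C)C(=O)N1[C@H](C)CC[C@H]1C | intermediate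
18 | (2R,5R)-1-(4-acetoxy-2,6,6-trimethyloct-1-en-7-yn-1-ylidene)-2,5-dimethylpyrrolidinium triflate (keteniminium salt) | C#CC(C)(C)CC(OC(C)=O)CC(C)=C=[N+]1[C@H](C)CC[C@H]1C.[O-]S(=O)(=O)C(F)(F)F | intermediate
19 | (2R,5R)-1-[(6R)-4-acetoxy-2,2,6-trimethylbicyclo[4.2.0]oct-1(8)-en-7-ylidene]-2,5-dimethylpyrrolidinium triflate | C1(=[N+]3[C@H](C)CC[C@H]3C)C=C2C(C)(C)CC(OC(C)=O)C[C@@]12C.[O-]S(=O)(=O)C(F)(F)F | intermediate
20 | (6R)-2,2,6-trimethyl-7-oxobicyclo[4.2.0]oct-1(8)-en-4-yl acetate (both C4 epimers; key-step product) | O=C1C=C2C(C)(C)CC(OC(C)=O)C[C@@]12C | intermediate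
21 | (7aR)-4,4,7a-trimethyl-2-oxo-2,4,5,6,7,7a-hexahydro-1-benzofuran-6-yl acetate (both C6 epimers) | O=C1C=C2C(C)(C)CC(OC(C)=O)C[C@@]2(C)O1 | intermediate
22 | (7aR)-6-hydroxy-4,4,7a-trimethyl-5,6,7,7a-tetrahydro-1-benzofuran-2(4H)-one (both C6 epimers) | O=C1C=C2C(C)(C)CC(O)C[C@@]2(C)O1 | intermediate
23 | (7aR)-4,4,7a-trimethyl-7,7a-dihydro-1-benzofuran-2,6(4H,5H)-dione | O=C1C=C2C(C)(C)CC(=O)C[C@@]2(C)O1 | intermediate
24 | (6S,7aR)-6-hydroxy-4,4,7a-trimethyl-5,6,7,7a-tetrahydro-1-benzofuran-2(4H)-one (loliolide) | O=C1C=C2C(C)(C)C[C@H](O)C[C@@]2(C)O1 | intermediate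
25 | (6S,7aR)-4,4,7a-trimethyl-2,4,5,6,7,7a-hexahydro-1-benzofuran-2,6-diol (both C2 epimers) | OC1C=C2C(C)(C)C[C@H](O)C[C@@]2(C)O1 | intermediate
26 | (6S,7aR)-2-methoxy-4,4,7a-trimethyl-2,4,5,6,7,7a-hexahydro-1-benzofuran-6-ol (both C2 epimers) | COC1C=C2C(C)(C)C[C@H](O)C[C@@]2(C)O1 | intermediate
27 | but-2-yn-1-ol | CC#CCO | starting material
28 | sodium 2,2-bis(2-methoxyethoxy)-3-methyl-2,5-dihydro-1,2-oxaaluminol-2-uide (cyclic alkenylaluminate) | [Na+].CC1=CCO[Al-]1(OCCOC)OCCOC | intermediate
29 | (Z)-3-iodobut-2-en-1-ol | C/C(I)=C/CO | intermediate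
30 | (Z)-tert-butyl[(3-iodobut-2-en-1-yl)oxy]dimethylsilane | C/C(I)=C/CO[Si](C)(C)C(C)(C)C | intermediate
31 | [4-{[tert-butyl(dimethyl)silyl]oxy}but-2-en-2-yl]lithium, lithium cis to the CH2O group | C/C([Li])=C/CO[Si](C)(C)C(C)(C)C | intermediate
32 | lithium [4-{[tert-butyl(dimethyl)silyl]oxy}but-2-en-2-yl]tri(propan-2-yloxy)borate, boron cis to the CH2O group | [Li+].C/C(=C/CO[Si](C)(C)C(C)(C)C)[B-](OC(C)C)(OC(C)C)OC(C)C | intermediate
33 | [(2E)-4-{[tert-butyl(dimethyl)silyl]oxy}but-2-en-2-yl]boronic acid, boron cis to the CH2O group | C/C(B(O)O)=C/CO[Si](C)(C)C(C)(C)C | intermediate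
34 | (2R,6S,7aR)-2-[(2Z)-4-{[tert-butyl(dimethyl)silyl]oxy}but-2-en-2-yl]-4,4,7a-trimethyl-2,4,5,6,7,7a-hexahydro-1-benzofuran-6-ol | C/C(=C/CO[Si](C)(C)C(C)(C)C)[C@H]1C=C2C(C)(C)C[C@H](O)C[C@@]2(C)O1 | intermediate
35 | (2Z)-3-[(2R,6S,7aR)-6-hydroxy-4,4,7a-trimethyl-2,4,5,6,7,7a-hexahydro-1-benzofuran-2-yl]but-2-en-1-ol | C/C(=C/CO)[C@H]1C=C2C(C)(C)C[C@H](O)C[C@@]2(C)O1 | intermediate
36 | (2R,6S,7aR)-2-[(2Z)-4-bromobut-2-en-2-yl]-4,4,7a-trimethyl-2,4,5,6,7,7a-hexahydro-1-benzofuran-6-ol | C/C(=C/CBr)[C@H]1C=C2C(C)(C)C[C@H](O)C[C@@]2(C)O1 | intermediate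
37 | [(2Z)-3-[(2R,6S,7aR)-6-hydroxy-4,4,7a-trimethyl-2,4,5,6,7,7a-hexahydro-1-benzofuran-2-yl]but-2-en-1-yl]triphenylphosphonium bromide | C/C(=C/C[P+](c3ccccc3)(c4ccccc4)c5ccccc5)[C@H]1C=C2C(C)(C)C[C@H](O)C[C@@]2(C)O1.[Br-] | intermediate
38 | (2E,4E,6E)-2,7-dimethylocta-2,4,6-trienedial | O=C/C(C)=C/C=C/C=C(C)/C=O | starting material
39 | methyl (triphenylphosphoranylidene)acetate | COC(=O)C=P(c1ccccc1)(c1ccccc1)c1ccccc1 | starting material
40 | methyl (2E,4E,6E,8E)-4,9-dimethyl-10-oxodeca-2,4,6,8-tetraenoate | COC(=O)/C=C/C(C)=C/C=C/C=C(C)/C=O | intermediate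
41 | (2R,6S,7aR)-4,4,7a-trimethyl-2-[(2Z)-4-(triphenyl-λ5-phosphanylidene)but-2-en-2-yl]-2,4,5,6,7,7a-hexahydro-1-benzofuran-6-ol (ylide) | C/C(=C/C=P(c3ccccc3)(c4ccccc4)c5ccccc5)[C@H]1C=C2C(C)(C)C[C@H](O)C[C@@]2(C)O1 | intermediate
42 | methyl (2E,4E,6E,8E,10E,12Z)-13-[(2R,6S,7aR)-6-hydroxy-4,4,7a-trimethyl-2,4,5,6,7,7a-hexahydro-1-benzofuran-2-yl]-4,9-dimethyltetradeca-2,4,6,8,10,12-hexaenoate | C/C(=C/C=C/C(C)=C/C=C/C=C(C)/C=C/C(=O)OC)[C@H]1C=C2C(C)(C)C[C@H](O)C[C@@]2(C)O1 | intermediate
43 | (2E,4E,6E,8E,10E,12Z)-13-[(2R,6S,7aR)-6-hydroxy-4,4,7a-trimethyl-2,4,5,6,7,7a-hexahydro-1-benzofuran-2-yl]-4,9-dimethyltetradeca-2,4,6,8,10,12-hexaen-1-ol | C/C(=C/C=C/C(C)=C/C=C/C=C(C)/C=C/CO)[C@H]1C=C2C(C)(C)C[C@H](O)C[C@@]2(C)O1 | target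

Total step count: 24. Longest linear sequence: 19 steps (1, 2, 3, 5–15, 19, 20, 21, 23, 24).

Steps most likely to fail

1. Step 9. The keteniminium ion may be consumed before ring closure (proton loss to an aminodiene, oligomerisation), or C6 may be delivered to C5 with low facial selectivity. The fallback is the alkene series, which uses only demonstrated reaction types, and it sets out from 17. Semihydrogenation (H2, Pd/CaCO3 poisoned with Pb(OAc)2, quinoline, EtOAc) gives the alkene amide F1. Its keteniminium ion (Tf2O, 2,6-di-tert-butyl-4-methylpyridine, ClCH2CH2Cl, 80 °C; aq. NaHCO3) undergoes the auxiliary-controlled intramolecular [2+2] cycloaddition with the vinyl group to the cis-fused cyclobutanone F2, the amine enantiomer being chosen to give 5R. Baeyer–Villiger oxidation (mCPBA) gives the saturated lactone F3 and methanolysis (K2CO3, MeOH) the hydroxy lactone F4. Selenenylation of the lactone enolate (LiN(i-Pr)2, 2.2 equiv; PhSeCl) gives the α-phenylselanyl lactone F5, and oxidation with H2O2 followed by syn-elimination restores the C6=C7 double bond. The route is rejoined at 22.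

2. Step 19. Ionisation of the non-aromatic acetal may be slow, or the catalyst may fail to overrule the almost unbiased faces at C8. The fallback makes the C8–C9 bond by carbonyl addition and sets out from 25. The alkenyllithium 31 (from 30, 3.5 equiv, Et2O/THF, −78 °C) adds to the open hydroxy-aldehyde form of the lactol to give the triol F6. Cyclodehydration through the allylic C8 cation (pyridinium p-toluenesulfonate, CH2Cl2, 0 °C), the reaction by which furanoid oxides ordinarily form, closes the dihydrofuran. The 8R and 8S epimers are separated by chromatography and the route is rejoined at 34.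

3. Step 23. The ylide may expel the C8 oxygen by vinylogous β-elimination, or the C11=C12 geometry may not be corrected without eroding the 9Z bond. The fallback reverses the polarity of the coupling and sets out from 35 and 40. MnO2 (CH2Cl2, 20 °C) oxidises 35 to the Z-enal F7. Aldehyde 40 is reduced (NaBH4, MeOH, 0 °C) to the hydroxy ester F8, converted (CBr4, PPh3) into the bromo ester F9, and turned by Michaelis–Arbuzov reaction with P(OEt)3 into the phosphonate F10. Horner–Wadsworth–Emmons reaction of F10 with F7 (NaN(SiMe3)2, THF, −78 °C), which favours E at the new bond and leaves the ring fragment free of carbanionic character, rejoins the route at 42.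

Further compounds

F1 | step 9 | 1-[(2R,5R)-2,5-dimethylpyrrolidin-1-yl]-2,6,6-trimethyl-1-oxooct-7-en-4-yl acetate (C2 and C4 epimers) | C=CC(C)(C)CC(OC(C)=O)CC(C)C(=O)N1[C@H](C)CC[C@H]1C
F2 | step 9 | (1S,6R)-2,2,6-trimethyl-7-oxobicyclo[4.2.0]octan-4-yl acetate (cis-fused; both C4 epimers) | O=C1C[C@H]2C(C)(C)CC(OC(C)=O)C[C@@]12C
F3 | step 9 | (3aS,7aR)-4,4,7a-trimethyl-2-oxooctahydro-1-benzofuran-6-yl acetate (both C6 epimers) | O=C1C[C@H]2C(C)(C)CC(OC(C)=O)C[C@@]2(C)O1
F4 | step 9 | (3aS,7aR)-6-hydroxy-4,4,7a-trimethylhexahydro-1-benzofuran-2(3H)-one (both C6 epimers) | O=C1C[C@H]2C(C)(C)CC(O)C[C@@]2(C)O1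
F5 | step 9 | 3-(phenylselanyl) derivative of F4 (selenium on the lactone α-carbon) | O=C1C([Se]c3ccccc3)[C@H]2C(C)(C)CC(O)C[C@@]2(C)O1
F6 | step 19 | (1R,3S,6Z)-6-[(3Z)-5-{[tert-butyl(dimethyl)silyl]oxy}-2-hydroxy-3-methylpent-3-en-1-ylidene]-1,5,5-trimethylcyclohexane-1,3-diol (both epimers at the new carbinol) | C/C(=C/CO[Si](C)(C)C(C)(C)C)C(O)/C=C1/C(C)(C)C[C@H](O)C[C@@]1(C)O
F7 | step 23 | (2Z)-3-[(2R,6S,7aR)-6-hydroxy-4,4,7a-trimethyl-2,4,5,6,7,7a-hexahydro-1-benzofuran-2-yl]but-2-enal | C/C(=C/C=O)[C@H]1C=C2C(C)(C)C[C@H](O)C[C@@]2(C)O1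
F8 | step 23 | methyl (2E,4E,6E,8E)-10-hydroxy-4,9-dimethyldeca-2,4,6,8-tetraenoate | COC(=O)/C=C/C(C)=C/C=C/C=C(C)/CO
F9 | step 23 | methyl (2E,4E,6E,8E)-10-bromo-4,9-dimethyldeca-2,4,6,8-tetraenoate | COC(=O)/C=C/C(C)=C/C=C/C=C(C)/CBr
F10 | step 23 | methyl (2E,4E,6E,8E)-10-(diethoxyphosphoryl)-4,9-dimethyldeca-2,4,6,8-tetraenoate | COC(=O)/C=C/C(C)=C/C=C/C=C(C)/CP(=O)(OCC)OCC
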